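## Retrosynthetic overview

1. Drimane numbering is used: ring A = C1–C5 and C10, ring B = C5–C10, C11 = benzylic CH2. Last events are desilylation, O-sulfation of the phenol ortho to C11 and debenzylation; the C9–C11 bond comes from a Negishi coupling of a benzylzinc reagent (benzene ring bought as 3-bromo-4,5-dihydroxybenzaldehyde) with the C9 enol triflate.
2. The enol triflate comes from the cis-fused C9 enone (conjugate reduction, triflation); the C10 methyl comes from angular methylation of the ring-fusion enolate; a C2 ester is cleared by hydrolysis and decarboxylation.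
3. Ring A is closed at C3–C4 by a hydrogen-atom-transfer radical cyclisation (reductive olefin–olefin coupling) of (S)-carvone carrying a 2-(methoxycarbonyl)allyl chain on C10.
4. Enabling feature: in ring B the C8 methyl is para to C5, and C5 carries C4 with its two methyls. This is the p-menthane pattern of carvone (isopropenyl = C4 plus both methyls, stereocentre = C5). C2 is a bare CH2, so a removable ester there can steer the 6-endo closure.
5. Order of rings: ring B (from carvone), then ring A (key step), then the preformed benzene ring is attached.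

Key step: step 2

Remark: read from the SMILES, H-5 and the C10 methyl lie on the same face (cis-fused decalin; 5R,10S in drimane numbering, 4aR,8aS in naphthalene numbering); the route is planned for this configuration.
Remark: aryl hydrogen sulfates are handled as salts; compound 22 and the target are written as the free hydrogen sulfates, the conjugate acids of the salts that would be isolated.

## Route

Step 1
Reactants: 1 (S)-(+)-carvone; 2 methyl 2-(bromomethyl)prop-2-enoate
Product: 4 methyl 2-{[(6S)-3-methyl-2-oxo-6-(prop-1-en-2-yl)cyclohex-3-en-1-yl]methyl}prop-2-enoate (both C1 epimers of the ring), via carvone lithium dienolate 3 (not isolated)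
Conditions: LiN(i-Pr)2 (1.05 equiv), THF, −78 °C; then 2 (1.1 equiv), −78 → −30 °C
Reagents that add atoms: none
Why: Kinetic deprotonation of the enone on the saturated side gives the cross-conjugated dienolate 3, which is alkylated at C10 by the very reactive allylic bromide (enolate alkylation by addition–elimination on the bromomethyl acrylate); the new C10 centre forms as an epimer mixture that does not matter because C10 is enolised again in step 5.

Step 2
Reactants: 4 methyl 2-{[(6S)-3-methyl-2-oxo-6-(prop-1-en-2-yl)cyclohex-3-en-1-yl]methyl}prop-2-enoate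
Product: 5 methyl (4aS)-4,4,7-trimethyl-8-oxo-1,2,3,4,4a,5,8,8a-octahydronaphthalene-2-carboxylate (epimers at C2 and C8a)
Conditions: Fe(acac)3 (30 mol%), PhSiH3 (2.5 equiv), EtOH/(CH2OH)2 5:1, 0.02 M, 60 °C
Reagents that add atoms: none
Why: An iron hydride formed from Fe(acac)3 and PhSiH3 transfers a hydrogen atom to the CH2 terminus of the isopropenyl group, which creates the second methyl on C4 and a nucleophilic tertiary radical at C4; this radical adds to C3, the unsubstituted beta-carbon of the acrylate, and the alpha-ester radical at C2 is reduced by divalent iron to the enolate and protonated by ethanol. The closest known reaction type is the iron-hydride reductive olefin–olefin coupling (hydrogen-atom-transfer Giese addition), used here intramolecularly, so that two olefinic carbons that are both electrophilic in two-electron terms are joined. Ring A (C4, C5, C10, C1, C2, C3) closes in the 6-endo-trig mode. No stereocentre of the target is created: C4 carries two methyls, C5 comes unchanged from carvone, C10 stays enolisable and is set in step 5, and C2 is cleared in step 4, so both C10 epimers of 4 can be used. The step needs hydrogen-atom transfer to the electron-rich 1,1-dialkyl olefin in preference to the acrylate and the enone, and 6-endo instead of 5-exo attack; the ester on C2 secures the latter by making C3 the electrophilic unhindered terminus and C2 a fully substituted carbon, and high dilution suppresses intermolecular addition.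

Step 3
Reactants: 5 methyl (4aS)-4,4,7-trimethyl-8-oxo-1,2,3,4,4a,5,8,8a-octahydronaphthalene-2-carboxylate
Product: 6 (4aS)-4,4,7-trimethyl-8-oxo-1,2,3,4,4a,5,8,8a-octahydronaphthalene-2-carboxylic acid (epimers at C2 and C8a)
Conditions: LiOH·H2O (3 equiv), THF/MeOH/H2O, 25 °C; then 1 M HCl to pH 3
Reagents that add atoms: lithium hydroxide (supplies the hydroxyl oxygen), [Li+].[OH-]
Why: Ester hydrolysis (saponification) with hydroxide frees the carboxylic acid needed for the radical decarboxylation without touching the enone or the C5 centre, which is not enolisable.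

Step 4
Reactants: 6 (4aS)-4,4,7-trimethyl-8-oxo-1,2,3,4,4a,5,8,8a-octahydronaphthalene-2-carboxylic acid
Product: 7 (4aS)-2,5,5-trimethyl-4a,5,6,7,8,8a-hexahydronaphthalen-1(4H)-one (both ring-fusion epimers at C8a)
Conditions: 9-mesityl-10-phenylacridinium tetrafluoroborate (5 mol%), PhSSPh (10 mol%), i-Pr2NEt (20 mol%), CF3CH2OH, 450 nm LEDs, 25 °C
Reagents that add atoms: none
Why: Photoredox hydrodecarboxylation: the excited acridinium oxidises the carboxylate, CO2 is lost and the secondary C2 radical takes a hydrogen atom from thiophenol formed in situ, so that the activating group and the C2 stereocentre disappear together.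

Step 5
Reactants: 7 (4aS)-2,5,5-trimethyl-4a,5,6,7,8,8a-hexahydronaphthalen-1(4H)-one
Product: 9 (4aR,8aS)-2,5,5,8a-tetramethyl-4a,5,6,7,8,8a-hexahydronaphthalen-1(4H)-one (cis-fused), via lithium dienolate 8 (not isolated)
Conditions: LiN(i-Pr)2 (1.1 equiv), THF, −78 °C; then MeI (3 equiv), DMPU, −78 → 0 °C
Reagents that add atoms: iodomethane, CI
Why: Angular enolate alkylation: the only alpha-prime hydrogen (at C10) is removed kinetically and methyl iodide should attack the planar C10 of dienolate 8 on the face of H-5, because the other face is blocked by the axial C4 methyl group (1,3-diaxial), which sets the quaternary C10 centre with cis ring fusion from either ring-fusion epimer of 7.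

Step 6
Reactants: 9 (4aR,8aS)-2,5,5,8a-tetramethyl-4a,5,6,7,8,8a-hexahydronaphthalen-1(4H)-one
Product: 11 (4aR,8aS)-2,5,5,8a-tetramethyl-3,4,4a,5,6,7,8,8a-octahydronaphthalen-1-yl trifluoromethanesulfonate, via lithium enolate 10 (not isolated)
Conditions: LiBH(s-Bu)3 (1.1 equiv), THF, −78 °C; then PhNTf2 (1.3 equiv), −78 → 25 °C
Reagents that add atoms: N-phenylbis(trifluoromethanesulfonimide), O=S(=O)(N(c1ccccc1)S(=O)(=O)C(F)(F)F)C(F)(F)F
Why: Conjugate (1,4) hydride reduction of the beta-unsubstituted enone by the bulky borohydride gives regiospecifically the C8=C9 enolate 10, which is trapped on oxygen by PhNTf2 (enol triflate formation); no stereocentre is created since C8 stays sp2.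

Step 7
Reactants: 12 3-bromo-4,5-dihydroxybenzaldehyde
Product: 13 4-(benzyloxy)-3-bromo-5-hydroxybenzaldehyde
Conditions: BnBr (1.0 equiv), K2CO3 (1.0 equiv), DMF, 25 °C
Reagents that add atoms: benzyl bromide, BrCc1ccccc1
Why: Williamson ether synthesis with one equivalent of weak base: the 4-hydroxyl, para to the formyl group and ortho to bromine, is the more acidic phenol and is the one benzylated, which marks the oxygen that will later carry the sulfate.

Step 8
Reactants: 13 4-(benzyloxy)-3-bromo-5-hydroxybenzaldehyde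
Product: 14 2-(benzyloxy)-3-bromo-5-(hydroxymethyl)phenol
Conditions: NaBH4 (1.0 equiv), MeOH/THF, 0 °C
Reagents that add atoms: none
Why: Chemoselective borohydride reduction of the aldehyde to the benzylic alcohol, with the aryl bromide and the benzyl ether untouched.

Step 9
Reactants: 14 2-(benzyloxy)-3-bromo-5-(hydroxymethyl)phenol
Product: 15 2-(benzyloxy)-1-bromo-3-[(triisopropylsilyl)oxy]-5-{[(triisopropylsilyl)oxy]methyl}benzene
Conditions: i-Pr3SiCl (2.5 equiv), imidazole (5 equiv), DMF, 25 °C
Reagents that add atoms: chlorotriisopropylsilane, CC(C)[Si](Cl)(C(C)C)C(C)C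
Why: Silyl ether formation on both the phenol and the primary alcohol with the bulky triisopropylsilyl group, which withstands organolithium, zinc and palladium reagents and is slow to migrate between neighbouring oxygens.

Step 10
Reactants: 15 2-(benzyloxy)-1-bromo-3-[(triisopropylsilyl)oxy]-5-{[(triisopropylsilyl)oxy]methyl}benzene
Product: 17 {2-(benzyloxy)-3-[(triisopropylsilyl)oxy]-5-{[(triisopropylsilyl)oxy]methyl}phenyl}methanol, via aryllithium 16 (not isolated)
Conditions: n-BuLi (1.1 equiv), THF, −78 °C; then (CH2O)n (excess), −78 → 25 °C; aq. NH4Cl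
Reagents that add atoms: formaldehyde (from paraformaldehyde), C=O
Why: Bromine–lithium exchange followed by addition of aryllithium 16 to formaldehyde (hydroxymethylation) brings in the carbon that becomes C11; the ortho benzyloxy group stabilises the aryllithium by chelation.

Step 11
Reactants: 17 {2-(benzyloxy)-3-[(triisopropylsilyl)oxy]-5-{[(triisopropylsilyl)oxy]methyl}phenyl}methanol
Product: 18 2-(benzyloxy)-1-(chloromethyl)-3-[(triisopropylsilyl)oxy]-5-{[(triisopropylsilyl)oxy]methyl}benzene
Conditions: PPh3 (1.2 equiv), N-chlorosuccinimide (1.2 equiv), CH2Cl2, 0 → 25 °C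
Reagents that add atoms: N-chlorosuccinimide, ClN1C(=O)CCC1=O
Why: Appel-type chlorination (PPh3 and N-chlorosuccinimide) turns the benzylic alcohol into the chloride under neutral conditions that spare both silyl ethers.

Step 12
Reactants: 18 2-(benzyloxy)-1-(chloromethyl)-3-[(triisopropylsilyl)oxy]-5-{[(triisopropylsilyl)oxy]methyl}benzene; 11 (4aR,8aS)-2,5,5,8a-tetramethyl-3,4,4a,5,6,7,8,8a-octahydronaphthalen-1-yl trifluoromethanesulfonate
Product: 20 2-(benzyloxy)-1-{[(4aR,8aS)-2,5,5,8a-tetramethyl-3,4,4a,5,6,7,8,8a-octahydronaphthalen-1-yl]methyl}-3-[(triisopropylsilyl)oxy]-5-{[(triisopropylsilyl)oxy]methyl}benzene, via benzylzinc chloride 19 (not isolated)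
Conditions: 18, Zn dust (1.5 equiv), LiCl (1.5 equiv), THF, 25 °C; then 11, Pd(OAc)2 (5 mol%), SPhos (10 mol%), THF, 25 → 50 °C
Reagents that add atoms: none
Why: Zinc insertion into the benzylic chloride gives benzylzinc chloride 19, which undergoes Negishi cross-coupling with the enol triflate (oxidative addition of zerovalent palladium into the C9–O bond, transmetalation, reductive elimination); the bulky electron-rich biarylphosphine is chosen for the tetrasubstituted triflate, and the C8=C9 double bond and both ring-fusion centres are untouched.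

Step 13
Reactants: 20 2-(benzyloxy)-1-{[(4aR,8aS)-2,5,5,8a-tetramethyl-3,4,4a,5,6,7,8,8a-octahydronaphthalen-1-yl]methyl}-3-[(triisopropylsilyl)oxy]-5-{[(triisopropylsilyl)oxy]methyl}benzene
Product: 21 2-{[(4aR,8aS)-2,5,5,8a-tetramethyl-3,4,4a,5,6,7,8,8a-octahydronaphthalen-1-yl]methyl}-6-[(triisopropylsilyl)oxy]-4-{[(triisopropylsilyl)oxy]methyl}phenol
Conditions: H2 (1 atm), Pd/C (10 wt%), EtOAc, 25 °C
Reagents that add atoms: none
Why: Hydrogenolysis of the aryl benzyl ether over palladium on carbon frees only the phenol that is to be sulfated, the tetrasubstituted C8=C9 alkene being too hindered to add hydrogen under these conditions.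

Step 14
Reactants: 21 2-{[(4aR,8aS)-2,5,5,8a-tetramethyl-3,4,4a,5,6,7,8,8a-octahydronaphthalen-1-yl]methyl}-6-[(triisopropylsilyl)oxy]-4-{[(triisopropylsilyl)oxy]methyl}phenol
Product: 22 2-{[(4aR,8aS)-2,5,5,8a-tetramethyl-3,4,4a,5,6,7,8,8a-octahydronaphthalen-1-yl]methyl}-6-[(triisopropylsilyl)oxy]-4-{[(triisopropylsilyl)oxy]methyl}phenyl hydrogen sulfate
Conditions: SO3·pyridine (5 equiv), pyridine, 50 °C
Reagents that add atoms: sulfur trioxide–pyridine complex, O=S(=O)([O-])[n+]1ccccc1
Why: O-Sulfation of the free phenol by the sulfur trioxide–pyridine complex; the basic medium avoids acid-induced addition of this phenol to the C8=C9 double bond.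

Step 15
Reactants: 22 2-{[(4aR,8aS)-2,5,5,8a-tetramethyl-3,4,4a,5,6,7,8,8a-octahydronaphthalen-1-yl]methyl}-6-[(triisopropylsilyl)oxy]-4-{[(triisopropylsilyl)oxy]methyl}phenyl hydrogen sulfate
Product: 23 2-hydroxy-4-(hydroxymethyl)-6-{[(4aR,8aS)-2,5,5,8a-tetramethyl-3,4,4a,5,6,7,8,8a-octahydronaphthalen-1-yl]methyl}phenyl hydrogen sulfate (target)
Conditions: Bu4NF (3 equiv), THF, 0 → 25 °C; pH 7 buffer; reversed-phase chromatography
Reagents that add atoms: none
Why: Fluoride-induced desilylation cleaves the aryl and the alkyl silyl ether, while the aryl sulfate monoester anion is inert to fluoride and mild base.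

## Compound list

1 | (S)-(+)-carvone, (5S)-2-methyl-5-(prop-1-en-2-yl)cyclohex-2-en-1-one | CC1=CC[C@@H](CC1=O)C(C)=C | starting material
2 | methyl 2-(bromomethyl)prop-2-enoate | C=C(CBr)C(=O)OC | starting material
3 | lithium (3S)-6-methyl-3-(prop-1-en-2-yl)cyclohexa-1,5-dien-1-olate (carvone lithium dienolate, formed in situ) | CC1=CC[C@H](C(C)=C)C=C1[O-].[Li+] | intermediate
4 | methyl 2-{[(6S)-3-methyl-2-oxo-6-(prop-1-en-2-yl)cyclohex-3-en-1-yl]methyl}prop-2-enoate (ring C1 epimers; this centre is reset in step 5) | CC1=CC[C@H](C(C)=C)C(CC(=C)C(=O)OC)C1=O | intermediate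
5 | methyl (4aS)-4,4,7-trimethyl-8-oxo-1,2,3,4,4a,5,8,8a-octahydronaphthalene-2-carboxylate (epimers at C2 and C8a; C2 is cleared in step 4, C8a reset in step 5) | CC1=CC[C@@H]2C(C)(C)CC(C(=O)OC)CC2C1=O | intermediate
6 | (4aS)-4,4,7-trimethyl-8-oxo-1,2,3,4,4a,5,8,8a-octahydronaphthalene-2-carboxylic acid (epimers at C2 and C8a) | CC1=CC[C@@H]2C(C)(C)CC(C(=O)O)CC2C1=O | intermediate
7 | (4aS)-2,5,5-trimethyl-4a,5,6,7,8,8a-hexahydronaphthalen-1(4H)-one (C8a epimers) | CC1=CC[C@@H]2C(C)(C)CCCC2C1=O | intermediate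
8 | lithium (4aR)-2,5,5-trimethyl-4,4a,5,6,7,8-hexahydronaphthalen-1-olate (ring-fusion dienolate, formed in situ) | CC1=CC[C@@H]2C(C)(C)CCCC2=C1[O-].[Li+] | intermediate
9 | (4aR,8aS)-2,5,5,8a-tetramethyl-4a,5,6,7,8,8a-hexahydronaphthalen-1(4H)-one (cis-fused) | CC1=CC[C@@H]2C(C)(C)CCC[C@]2(C)C1=O | intermediate
10 | lithium (4aR,8aS)-2,5,5,8a-tetramethyl-3,4,4a,5,6,7,8,8a-octahydronaphthalen-1-olate (formed in situ) | CC1=C([O-])[C@@]2(C)CCCC(C)(C)[C@H]2CC1.[Li+] | intermediate
11 | (4aR,8aS)-2,5,5,8a-tetramethyl-3,4,4a,5,6,7,8,8a-octahydronaphthalen-1-yl trifluoromethanesulfonate | CC1=C(OS(=O)(=O)C(F)(F)F)[C@@]2(C)CCCC(C)(C)[C@H]2CC1 | intermediate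
12 | 3-bromo-4,5-dihydroxybenzaldehyde | Brc1cc(C=O)cc(O)c1O | starting material
13 | 4-(benzyloxy)-3-bromo-5-hydroxybenzaldehyde | Brc1cc(C=O)cc(O)c1OCc1ccccc1 | intermediate
14 | 2-(benzyloxy)-3-bromo-5-(hydroxymethyl)phenol | Brc1cc(CO)cc(O)c1OCc1ccccc1 | intermediate
15 | 2-(benzyloxy)-1-bromo-3-[(triisopropylsilyl)oxy]-5-{[(triisopropylsilyl)oxy]methyl}benzene | Brc1cc(CO[Si](C(C)C)(C(C)C)C(C)C)cc(O[Si](C(C)C)(C(C)C)C(C)C)c1OCc1ccccc1 | intermediate
16 | {2-(benzyloxy)-3-[(triisopropylsilyl)oxy]-5-{[(triisopropylsilyl)oxy]methyl}phenyl}lithium (formed in situ) | [Li]c1cc(CO[Si](C(C)C)(C(C)C)C(C)C)cc(O[Si](C(C)C)(C(C)C)C(C)C)c1OCc1ccccc1 | intermediate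
17 | {2-(benzyloxy)-3-[(triisopropylsilyl)oxy]-5-{[(triisopropylsilyl)oxy]methyl}phenyl}methanol | OCc1cc(CO[Si](C(C)C)(C(C)C)C(C)C)cc(O[Si](C(C)C)(C(C)C)C(C)C)c1OCc1ccccc1 | intermediate
18 | 2-(benzyloxy)-1-(chloromethyl)-3-[(triisopropylsilyl)oxy]-5-{[(triisopropylsilyl)oxy]methyl}benzene | ClCc1cc(CO[Si](C(C)C)(C(C)C)C(C)C)cc(O[Si](C(C)C)(C(C)C)C(C)C)c1OCc1ccccc1 | intermediate
19 | {2-(benzyloxy)-3-[(triisopropylsilyl)oxy]-5-{[(triisopropylsilyl)oxy]methyl}benzyl}zinc chloride (formed in situ) | Cl[Zn]Cc1cc(CO[Si](C(C)C)(C(C)C)C(C)C)cc(O[Si](C(C)C)(C(C)C)C(C)C)c1OCc1ccccc1 | intermediate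
20 | 2-(benzyloxy)-1-{[(4aR,8aS)-2,5,5,8a-tetramethyl-3,4,4a,5,6,7,8,8a-octahydronaphthalen-1-yl]methyl}-3-[(triisopropylsilyl)oxy]-5-{[(triisopropylsilyl)oxy]methyl}benzene | CC1=C(Cc2cc(CO[Si](C(C)C)(C(C)C)C(C)C)cc(O[Si](C(C)C)(C(C)C)C(C)C)c2OCc2ccccc2)[C@@]2(C)CCCC(C)(C)[C@H]2CC1 | intermediate
21 | 2-{[(4aR,8aS)-2,5,5,8a-tetramethyl-3,4,4a,5,6,7,8,8a-octahydronaphthalen-1-yl]methyl}-6-[(triisopropylsilyl)oxy]-4-{[(triisopropylsilyl)oxy]methyl}phenol | CC1=C(Cc2cc(CO[Si](C(C)C)(C(C)C)C(C)C)cc(O[Si](C(C)C)(C(C)C)C(C)C)c2O)[C@@]2(C)CCCC(C)(C)[C@H]2CC1 | intermediate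
22 | 2-{[(4aR,8aS)-2,5,5,8a-tetramethyl-3,4,4a,5,6,7,8,8a-octahydronaphthalen-1-yl]methyl}-6-[(triisopropylsilyl)oxy]-4-{[(triisopropylsilyl)oxy]methyl}phenyl hydrogen sulfate | CC1=C(Cc2cc(CO[Si](C(C)C)(C(C)C)C(C)C)cc(O[Si](C(C)C)(C(C)C)C(C)C)c2OS(=O)(=O)O)[C@@]2(C)CCCC(C)(C)[C@H]2CC1 | intermediate
23 | 2-hydroxy-4-(hydroxymethyl)-6-{[(4aR,8aS)-2,5,5,8a-tetramethyl-3,4,4a,5,6,7,8,8a-octahydronaphthalen-1-yl]methyl}phenyl hydrogen sulfate | CC1=C(Cc2cc(CO)cc(O)c2OS(=O)(=O)O)[C@@]2(C)CCCC(C)(C)[C@H]2CC1 | target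

## Step count and risks

Total step count: 15 (steps 1–6 on the terpene, steps 7–11 on the arene, steps 12–15 after the union).
Longest linear sequence: 10 steps from (S)-carvone (steps 1–6 and 12–15).

Three steps most likely to fail:

Step 2 (key step). What may go wrong: hydrogen-atom transfer to the acrylate or the enone instead of the isopropenyl group, so that the acceptor is simply reduced or the ring closes through the wrong radical, and intermolecular radical addition at higher concentration. Fallback, setting out from 4 and coming back at 5: the tertiary radical is made regiospecifically from a halide instead of by hydrogen-atom transfer. Markovnikov addition of HCl (gas, CH2Cl2, −20 °C) to the isopropenyl group of 4 would give the tertiary chloride methyl 2-{[(6S)-6-(2-chloropropan-2-yl)-3-methyl-2-oxocyclohex-3-en-1-yl]methyl}prop-2-enoate F1. Slow addition of Bu3SnH with AIBN in benzene at 80 °C would abstract chlorine, and the same C4 radical would close 6-endo onto C3 to give 5.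

Step 5. What may go wrong: deprotonation at the gamma position instead of the hindered ring-fusion C–H, O-methylation, or poor facial selectivity in the attack of methyl iodide. Fallback, setting out from 1 and coming back at 9: the quaternary centre is built on the monocyclic ketone before ring A is closed, relying on the expected entry of the second electrophile anti to the C5 substituent.
- Dienolate 3 would be alkylated with 2,3-dibromopropene to (5S)-6-(2-bromoprop-2-en-1-yl)-2-methyl-5-(prop-1-en-2-yl)cyclohex-2-en-1-one F2.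
- Deprotonation with LiN(i-Pr)2 to its lithium dienolate F3 and methylation with MeI trans to the isopropenyl group would give (5R,6S)-6-(2-bromoprop-2-en-1-yl)-2,6-dimethyl-5-(prop-1-en-2-yl)cyclohex-2-en-1-one F4.
- Methoxycarbonylation of the vinyl bromide (Pd(OAc)2, PPh3, CO, MeOH, Et3N) would give the acrylate methyl 2-{[(1S,6R)-1,3-dimethyl-2-oxo-6-(prop-1-en-2-yl)cyclohex-3-en-1-yl]methyl}prop-2-enoate F5.
- The iron-hydride cyclisation of step 2 would then give the cis-fused keto ester methyl (4aR,8aS)-4,4,7,8a-tetramethyl-8-oxo-1,2,3,4,4a,5,8,8a-octahydronaphthalene-2-carboxylate F6.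
- Saponification to the acid (4aR,8aS)-4,4,7,8a-tetramethyl-8-oxo-1,2,3,4,4a,5,8,8a-octahydronaphthalene-2-carboxylic acid F7 and the photoredox hydrodecarboxylation of step 4 would deliver 9.

Step 12. What may go wrong: slow oxidative addition and transmetalation at the tetrasubstituted enol triflate flanked by the quaternary C10, with homocoupling or protonation of the benzylzinc reagent taking over. Fallback, setting out from 11 (with aryllithium 16 made from 15 as in step 10) and coming back at 20: C11 is placed on the terpene and joined to the arene by allylic substitution.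
- Methoxycarbonylation of 11 (Pd(OAc)2, PPh3, CO, MeOH, Et3N, DMF) would give methyl (4aR,8aS)-2,5,5,8a-tetramethyl-3,4,4a,5,6,7,8,8a-octahydronaphthalene-1-carboxylate F8.
- Reduction with i-Bu2AlH would give the allylic alcohol [(4aR,8aS)-2,5,5,8a-tetramethyl-3,4,4a,5,6,7,8,8a-octahydronaphthalen-1-yl]methanol F9.
- CBr4 and PPh3 would give the allylic bromide (4aR,8aS)-1-(bromomethyl)-2,5,5,8a-tetramethyl-3,4,4a,5,6,7,8,8a-octahydronaphthalene F10.
- Displacement of the primary bromide by aryllithium 16 with catalytic CuBr·SMe2 at −78 °C would give 20; attack at the tetrasubstituted C8 is disfavoured.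

Further compounds

F1 | step 2 | methyl 2-{[(6S)-6-(2-chloropropan-2-yl)-3-methyl-2-oxocyclohex-3-en-1-yl]methyl}prop-2-enoate (ring C1 epimers) | CC1=CC[C@H](C(C)(C)Cl)C(CC(=C)C(=O)OC)C1=O
F2 | step 5 | (5S)-6-(2-bromoprop-2-en-1-yl)-2-methyl-5-(prop-1-en-2-yl)cyclohex-2-en-1-one (C6 epimers) | CC1=CC[C@H](C(C)=C)C(CC(Br)=C)C1=O
F3 | step 5 | lithium dienolate of F2 | CC1=CC[C@H](C(C)=C)C(CC(Br)=C)=C1[O-].[Li+]
F4 | step 5 | (5R,6S)-6-(2-bromoprop-2-en-1-yl)-2,6-dimethyl-5-(prop-1-en-2-yl)cyclohex-2-en-1-one | CC1=CC[C@H](C(C)=C)[C@](C)(CC(Br)=C)C1=O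
F5 | step 5 | methyl 2-{[(1S,6R)-1,3-dimethyl-2-oxo-6-(prop-1-en-2-yl)cyclohex-3-en-1-yl]methyl}prop-2-enoate | CC1=CC[C@H](C(C)=C)[C@](C)(CC(=C)C(=O)OC)C1=O
F6 | step 5 | methyl (4aR,8aS)-4,4,7,8a-tetramethyl-8-oxo-1,2,3,4,4a,5,8,8a-octahydronaphthalene-2-carboxylate (C2 epimers) | CC1=CC[C@@H]2C(C)(C)CC(C(=O)OC)C[C@]2(C)C1=O
F7 | step 5 | (4aR,8aS)-4,4,7,8a-tetramethyl-8-oxo-1,2,3,4,4a,5,8,8a-octahydronaphthalene-2-carboxylic acid (C2 epimers) | CC1=CC[C@@H]2C(C)(C)CC(C(=O)O)C[C@]2(C)C1=O
F8 | step 12 | methyl (4aR,8aS)-2,5,5,8a-tetramethyl-3,4,4a,5,6,7,8,8a-octahydronaphthalene-1-carboxylate | CC1=C(C(=O)OC)[C@@]2(C)CCCC(C)(C)[C@H]2CC1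
F9 | step 12 | [(4aR,8aS)-2,5,5,8a-tetramethyl-3,4,4a,5,6,7,8,8a-octahydronaphthalen-1-yl]methanol | CC1=C(CO)[C@@]2(C)CCCC(C)(C)[C@H]2CC1
F10 | step 12 | (4aR,8aS)-1-(bromomethyl)-2,5,5,8a-tetramethyl-3,4,4a,5,6,7,8,8a-octahydronaphthalene | CC1=C(CBr)[C@@]2(C)CCCC(C)(C)[C@H]2CC1
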